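**Assumption:** atom labels C1–C11 follow bisabolane numbering (C1 = C(Cl)Me, C2 = CHBr, C4 = ring CH carrying the oxane, C5 = CHOAc, C7 = O–C(Me) of the oxane, C8 = CHOH, C10 = CHBr of the oxane, C11 = CMe2); all unnumbered reagents are commercial.

## Retrosynthetic overview

1. Oxane (formed last): C11–O/C10–Br by 6-endo bromoetherification of the C7 tertiary alcohol onto a prenyl olefin; prenyl from allyl by cross-metathesis; C8–C9 by Cram-chelate allylation of a C8 aldehyde.
2. Ring Br/Cl (key step, not a BrCl addition, which would open trans-diaxially and give the wrong C1/C2 diastereomer): syn-dihydroxylation anti to the C5 acetate, cyclic sulfate, SN2 bromide at C2, then bromonium-relayed chloride at C1, done before any side-chain olefin exists.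
3. C7: 1,3-chelation-controlled addition of a formyl-anion equivalent to a cis-β-hydroxy methyl ketone.
4. Carbocycle (formed first): Evans syn-aldol (sets C4/C5), then ring-closing metathesis.
5. Ring order: cyclohexene → halogenated cyclohexane → oxane.

## Route

Step 1
Reactants: 1 (4S)-4-benzyl-1,3-oxazolidin-2-one; 2 pent-4-enoyl chloride
Product: 3 (4S)-4-benzyl-3-(pent-4-enoyl)-1,3-oxazolidin-2-one
Conditions: Et3N, DMAP (cat.), CH2Cl2, 0 °C to rt
Reagents that add atoms: none
Why: DMAP-catalysed N-acylation of the oxazolidinone by the acid chloride installs the Evans auxiliary; no stereocenter is formed.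

Step 2
Reactants: 4 3-methylbut-3-en-1-ol
Product: 5 3-methylbut-3-enal
Conditions: Dess–Martin periodinane, NaHCO3, CH2Cl2, 0 °C; solution used at once
Reagents that add atoms: none
Why: Buffered Dess–Martin oxidation gives the β,γ-unsaturated aldehyde under neutral conditions that avoid isomerisation into conjugation.

Step 3
Reactants: 3 (4S)-4-benzyl-3-(pent-4-enoyl)-1,3-oxazolidin-2-one; 5 3-methylbut-3-enal
Product: 7 (4S)-4-benzyl-3-[(2S,3R)-3-hydroxy-5-methyl-2-(prop-2-en-1-yl)hex-5-enoyl]-1,3-oxazolidin-2-one, via boron enolate 6 (not isolated)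
Conditions: Bu2BOTf, i-Pr2NEt, CH2Cl2, −78 to 0 °C; then 5, −78 to 0 °C; pH 7 buffer, MeOH, H2O2
Reagents that add atoms: none
Why: Evans syn-aldol, in which the (Z)-boron enolate reacts through a Zimmerman–Traxler chair on the face away from the benzyl group, setting C4 (S) and C5 (R) in the syn relationship that becomes cis on the ring.

Step 4
Reactants: 7 (4S)-4-benzyl-3-[(2S,3R)-3-hydroxy-5-methyl-2-(prop-2-en-1-yl)hex-5-enoyl]-1,3-oxazolidin-2-one
Product: 8 (4S)-4-benzyl-3-[(1S,6R)-6-hydroxy-4-methylcyclohex-3-ene-1-carbonyl]-1,3-oxazolidin-2-one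
Conditions: second-generation Grubbs catalyst RuCl2(=CHPh)(PCy3)(H2IMes) (3 mol%), CH2Cl2, 40 °C
Reagents that add atoms: none
Why: Ring-closing metathesis of the allyl and methallyl arms closes the carbocycle as the trisubstituted C1=C2 olefin without touching a stereocenter.

Step 5
Reactants: 8 (4S)-4-benzyl-3-[(1S,6R)-6-hydroxy-4-methylcyclohex-3-ene-1-carbonyl]-1,3-oxazolidin-2-one
Product: 9 (1S,6R)-6-hydroxy-N-methoxy-N,4-dimethylcyclohex-3-ene-1-carboxamide
Conditions: MeONHMe·HCl, AlMe3, THF/CH2Cl2, −10 to 0 °C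
Reagents that add atoms: N,O-dimethylhydroxylamine hydrochloride, CNOC.Cl
Why: Aluminium-amide aminolysis (Weinreb amide formation) cleaves the auxiliary at the exocyclic carbonyl, helped by the β-hydroxyl, without epimerising C4.

Step 6
Reactants: 9 (1S,6R)-6-hydroxy-N-methoxy-N,4-dimethylcyclohex-3-ene-1-carboxamide
Product: 10 1-[(1S,6R)-6-hydroxy-4-methylcyclohex-3-en-1-yl]ethan-1-one
Conditions: MeMgBr (3 equiv), THF, −20 to 0 °C; NH4Cl quench
Reagents that add atoms: methylmagnesium bromide, C[Mg]Br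
Why: Weinreb ketone synthesis, in which the chelated tetrahedral intermediate stops at mono-addition and protects the α-stereocenter until work-up.

Step 7
Reactants: 10 1-[(1S,6R)-6-hydroxy-4-methylcyclohex-3-en-1-yl]ethan-1-one
Product: 11 (1S)-1-(1,3-dithian-2-yl)-1-[(1S,6R)-6-hydroxy-4-methylcyclohex-3-en-1-yl]ethan-1-ol
Conditions: 1,3-dithiane, n-BuLi, THF, −30 °C (2.5 equiv of the lithio reagent); then 10, −78 to −30 °C
Reagents that add atoms: 1,3-dithiane, C1CSCSC1
Why: Corey–Seebach dithiane addition under 1,3-chelation (Cram–Reetz) control, in which the C5 alkoxide and the ketone oxygen form a cis-fused six-membered chelate and the nucleophile enters anti to the C3 methylene on the convex face, setting C7 (S).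

Step 8
Reactants: 11 (1S)-1-(1,3-dithian-2-yl)-1-[(1S,6R)-6-hydroxy-4-methylcyclohex-3-en-1-yl]ethan-1-ol
Product: 12 (1R,6S)-6-[(1S)-1-(1,3-dithian-2-yl)-1-hydroxyethyl]-3-methylcyclohex-3-en-1-yl acetate
Conditions: Ac2O, pyridine, DMAP (cat.), CH2Cl2, 0 °C
Reagents that add atoms: acetic anhydride, CC(=O)OC(C)=O
Why: Chemoselective DMAP-catalysed acetylation of the secondary C5 hydroxyl over the hindered tertiary C7 hydroxyl installs the target acetate while C5 is still unhindered.

Step 9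
Reactants: 12 (1R,6S)-6-[(1S)-1-(1,3-dithian-2-yl)-1-hydroxyethyl]-3-methylcyclohex-3-en-1-yl acetate
Product: 13 (1R,6S)-6-[(2S)-2-hydroxy-1,1-dimethoxypropan-2-yl]-3-methylcyclohex-3-en-1-yl acetate
Conditions: PhI(OCOCF3)2, MeOH, 0 °C to rt
Reagents that add atoms: methanol, CO
Why: Stork–Zhao oxidative dethioacetalisation in methanol exchanges the oxidation-sensitive dithiane for a dimethyl acetal that survives OsO4 and RuO4.

Step 10
Reactants: 13 (1R,6S)-6-[(2S)-2-hydroxy-1,1-dimethoxypropan-2-yl]-3-methylcyclohex-3-en-1-yl acetate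
Product: 14 (1R,2S,4S,5R)-4,5-dihydroxy-2-[(2S)-2-hydroxy-1,1-dimethoxypropan-2-yl]-5-methylcyclohexyl acetate
Conditions: OsO4 (2 mol%), NMO, acetone/H2O, rt
Reagents that add atoms: 4-methylmorpholine N-oxide, C[N+]1([O-])CCOCC1; water, O
Why: Upjohn syn-dihydroxylation of the only olefin from the face anti to the pseudoaxial C5 acetate (the bulky C4 group sits pseudoequatorial) places both new C1 and C2 hydroxyls trans to the two ring substituents.

Step 11
Reactants: 14 (1R,2S,4S,5R)-4,5-dihydroxy-2-[(2S)-2-hydroxy-1,1-dimethoxypropan-2-yl]-5-methylcyclohexyl acetate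
Product: 16 (1R,2S,4S,5R)-2-[(2S)-2-hydroxy-1,1-dimethoxypropan-2-yl]-5-methyl-4,5-(sulfonyldioxy)cyclohexyl acetate, via cyclic sulfite 15 (not isolated)
Conditions: SOCl2, Et3N, CH2Cl2, 0 °C; then RuCl3 (cat.), NaIO4, MeCN/CCl4/H2O, 0 °C
Reagents that add atoms: thionyl chloride, O=S(Cl)Cl; sodium periodate, [Na+].[O-]I(=O)(=O)=O
Why: Sharpless cyclic sulfate formation (cyclic sulfite, then RuO4 oxidation) activates the cis-diol at both carbons without changing any stereocenter, the hindered tertiary C7 hydroxyl reacting far more slowly than the 1,2-diol.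

Step 12
Reactants: 16 (1R,2S,4S,5R)-2-[(2S)-2-hydroxy-1,1-dimethoxypropan-2-yl]-5-methyl-4,5-(sulfonyldioxy)cyclohexyl acetate
Product: 18 (1R,2S,4R,5R)-4-bromo-5-chloro-2-[(2S)-2-hydroxy-1-oxopropan-2-yl]-5-methylcyclohexyl acetate, via lithium bromo sulfate 17 (not isolated)
Conditions: LiBr, THF, 40 °C; then conc. aq HCl/Et2O (two-phase), 0 °C to rt
Reagents that add atoms: lithium bromide, [Li+].[Br-]; hydrogen chloride, Cl; water, O
Why: Proposed new method: bromide opens the cyclic sulfate by SN2 at the secondary C2 (axial C–O, inversion, equatorial bromide), then acid ionises the tertiary C1 alkyl sulfate to a cation that the C2 bromine bridges from its own face, so chloride enters C1 anti to bromine with net retention and gives the trans-diequatorial 1-chloro-2-bromide (C1 R, C2 R) while the aqueous acid hydrolyses the acetal; the closest known reactions are Sharpless halide opening of cyclic sulfates, Lucas-type tertiary chloride formation and Winstein bromonium participation.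

Step 13
Reactants: 18 (1R,2S,4R,5R)-4-bromo-5-chloro-2-[(2S)-2-hydroxy-1-oxopropan-2-yl]-5-methylcyclohexyl acetate
Product: 19 (1R,2S,4R,5R)-4-bromo-5-chloro-2-[(2S,3S)-2,3-dihydroxyhex-5-en-2-yl]-5-methylcyclohexyl acetate
Conditions: indium metal (In), allyl bromide, THF/H2O, rt
Reagents that add atoms: allyl bromide, C=CCBr
Why: Indium-mediated Barbier allylation under Cram-chelate control, in which indium bridges the aldehyde oxygen and the free C7 hydroxyl and the allyl group adds from the side of the C7 methyl and not the cyclohexyl group, setting C8 (S).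

Step 14
Reactants: 19 (1R,2S,4R,5R)-4-bromo-5-chloro-2-[(2S,3S)-2,3-dihydroxyhex-5-en-2-yl]-5-methylcyclohexyl acetate
Product: 20 (1R,2S,4R,5R)-4-bromo-5-chloro-2-[(2S,3S)-2-hydroxy-3-(triethylsilyloxy)hex-5-en-2-yl]-5-methylcyclohexyl acetate
Conditions: TESCl, imidazole, DMAP (cat.), DMF, 0 °C
Reagents that add atoms: chlorotriethylsilane, CC[Si](Cl)(CC)CC
Why: Selective silylation of the secondary C8 hydroxyl (the tertiary C7 hydroxyl is inert) removes the competing 5-endo nucleophile for the bromoetherification.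

Step 15
Reactants: 20 (1R,2S,4R,5R)-4-bromo-5-chloro-2-[(2S,3S)-2-hydroxy-3-(triethylsilyloxy)hex-5-en-2-yl]-5-methylcyclohexyl acetate
Product: 21 (1R,2S,4R,5R)-4-bromo-5-chloro-2-[(2S,3S)-2-hydroxy-6-methyl-3-(triethylsilyloxy)hept-5-en-2-yl]-5-methylcyclohexyl acetate
Conditions: 2-methylbut-2-ene (excess), second-generation Grubbs catalyst RuCl2(=CHPh)(PCy3)(H2IMes) (5 mol%), CH2Cl2, 40 °C
Reagents that add atoms: 2-methylbut-2-ene, CC=C(C)C
Why: Olefin cross-metathesis converts the terminal allyl group into the prenyl terminus; no stereocenter is involved.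

Step 16
Reactants: 21 (1R,2S,4R,5R)-4-bromo-5-chloro-2-[(2S,3S)-2-hydroxy-6-methyl-3-(triethylsilyloxy)hept-5-en-2-yl]-5-methylcyclohexyl acetate
Product: 23 (1R,2S,4R,5R)-4-bromo-2-[(2S,3S,5S)-5-bromo-3-hydroxy-2,6,6-trimethyloxan-2-yl]-5-chloro-5-methylcyclohexyl acetate, via silyl-protected bromooxane 22 (not isolated)
Conditions: 2,4,4,6-tetrabromocyclohexa-2,5-dien-1-one (TBCO), MeNO2, 0 °C to rt; then HF·pyridine, THF, 0 °C
Reagents that add atoms: 2,4,4,6-tetrabromocyclohexa-2,5-dien-1-one, O=C1C(Br)=CC(Br)(Br)C=C1Br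
Why: 6-endo Markovnikov bromoetherification, in which the C7 hydroxyl opens the C10–C11 bromonium at the tertiary carbon through a chair with bromine and the cyclohexyl group equatorial and the C7 methyl and C8 silyloxy group axial, setting C10 (S), after which fluoride frees the C8 hydroxyl.

## Compound list

1 | (4S)-4-benzyl-1,3-oxazolidin-2-one | O=C1N[C@@H](Cc2ccccc2)CO1 | starting material
2 | pent-4-enoyl chloride | C=CCCC(Cl)=O | starting material
3 | (4S)-4-benzyl-3-(pent-4-enoyl)-1,3-oxazolidin-2-one | C=CCCC(=O)N1[C@@H](Cc2ccccc2)COC1=O | intermediate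
4 | 3-methylbut-3-en-1-ol | CC(=C)CCO | starting material
5 | 3-methylbut-3-enal | CC(=C)CC=O | intermediate
6 | (Z)-dibutylboron enolate of 3 | C=CC/C=C(\OB(CCCC)CCCC)N1[C@@H](Cc2ccccc2)COC1=O | intermediate (not isolated)
7 | (4S)-4-benzyl-3-[(2S,3R)-3-hydroxy-5-methyl-2-(prop-2-en-1-yl)hex-5-enoyl]-1,3-oxazolidin-2-one | C=CC[C@@H]([C@H](O)CC(C)=C)C(=O)N1[C@@H](Cc2ccccc2)COC1=O | intermediate
8 | (4S)-4-benzyl-3-[(1S,6R)-6-hydroxy-4-methylcyclohex-3-ene-1-carbonyl]-1,3-oxazolidin-2-one | CC1=CC[C@@H]([C@H](O)C1)C(=O)N1[C@@H](Cc2ccccc2)COC1=O | intermediate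
9 | (1S,6R)-6-hydroxy-N-methoxy-N,4-dimethylcyclohex-3-ene-1-carboxamide | CC1=CC[C@@H]([C@H](O)C1)C(=O)N(C)OC | intermediate
10 | 1-[(1S,6R)-6-hydroxy-4-methylcyclohex-3-en-1-yl]ethan-1-one | CC1=CC[C@@H]([C@H](O)C1)C(C)=O | intermediate
11 | (1S)-1-(1,3-dithian-2-yl)-1-[(1S,6R)-6-hydroxy-4-methylcyclohex-3-en-1-yl]ethan-1-ol | CC1=CC[C@@H]([C@H](O)C1)[C@](C)(O)C1SCCCS1 | intermediate
12 | (1R,6S)-6-[(1S)-1-(1,3-dithian-2-yl)-1-hydroxyethyl]-3-methylcyclohex-3-en-1-yl acetate | CC1=CC[C@@H]([C@H](OC(C)=O)C1)[C@](C)(O)C1SCCCS1 | intermediate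
13 | (1R,6S)-6-[(2S)-2-hydroxy-1,1-dimethoxypropan-2-yl]-3-methylcyclohex-3-en-1-yl acetate | CC1=CC[C@@H]([C@H](OC(C)=O)C1)[C@](C)(O)C(OC)OC | intermediate
14 | (1R,2S,4S,5R)-4,5-dihydroxy-2-[(2S)-2-hydroxy-1,1-dimethoxypropan-2-yl]-5-methylcyclohexyl acetate | C[C@]1(O)[C@@H](O)C[C@@H]([C@H](OC(C)=O)C1)[C@](C)(O)C(OC)OC | intermediate
15 | 4,5-cyclic sulfite of 14 (mixture at sulfur) | C[C@]1(OS(=O)O2)[C@@H]2C[C@@H]([C@H](OC(C)=O)C1)[C@](C)(O)C(OC)OC | intermediate (not isolated)
16 | (1R,2S,4S,5R)-2-[(2S)-2-hydroxy-1,1-dimethoxypropan-2-yl]-5-methyl-4,5-(sulfonyldioxy)cyclohexyl acetate (4,5-cyclic sulfate of 14) | C[C@]1(OS(=O)(=O)O2)[C@@H]2C[C@@H]([C@H](OC(C)=O)C1)[C@](C)(O)C(OC)OC | intermediate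
17 | lithium (1R,2R,4S,5R)-5-acetoxy-2-bromo-4-[(2S)-2-hydroxy-1,1-dimethoxypropan-2-yl]-1-methylcyclohexyl sulfate | [Li+].C[C@]1(OS(=O)(=O)[O-])[C@H](Br)C[C@@H]([C@H](OC(C)=O)C1)[C@](C)(O)C(OC)OC | intermediate (not isolated)
18 | (1R,2S,4R,5R)-4-bromo-5-chloro-2-[(2S)-2-hydroxy-1-oxopropan-2-yl]-5-methylcyclohexyl acetate | C[C@]1(Cl)[C@H](Br)C[C@@H]([C@H](OC(C)=O)C1)[C@](C)(O)C=O | intermediate
19 | (1R,2S,4R,5R)-4-bromo-5-chloro-2-[(2S,3S)-2,3-dihydroxyhex-5-en-2-yl]-5-methylcyclohexyl acetate | C[C@]1(Cl)[C@H](Br)C[C@@H]([C@H](OC(C)=O)C1)[C@](C)(O)[C@@H](O)CC=C | intermediate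
20 | (1R,2S,4R,5R)-4-bromo-5-chloro-2-[(2S,3S)-2-hydroxy-3-(triethylsilyloxy)hex-5-en-2-yl]-5-methylcyclohexyl acetate | C[C@]1(Cl)[C@H](Br)C[C@@H]([C@H](OC(C)=O)C1)[C@](C)(O)[C@@H](O[Si](CC)(CC)CC)CC=C | intermediate
21 | (1R,2S,4R,5R)-4-bromo-5-chloro-2-[(2S,3S)-2-hydroxy-6-methyl-3-(triethylsilyloxy)hept-5-en-2-yl]-5-methylcyclohexyl acetate | C[C@]1(Cl)[C@H](Br)C[C@@H]([C@H](OC(C)=O)C1)[C@](C)(O)[C@@H](O[Si](CC)(CC)CC)CC=C(C)C | intermediate
22 | (1R,2S,4R,5R)-4-bromo-2-[(2S,3S,5S)-5-bromo-2,6,6-trimethyl-3-(triethylsilyloxy)oxan-2-yl]-5-chloro-5-methylcyclohexyl acetate | C[C@]1(Cl)[C@H](Br)C[C@@H]([C@H](OC(C)=O)C1)[C@]1(C)OC(C)(C)[C@@H](Br)C[C@@H]1O[Si](CC)(CC)CC | intermediate (not isolated)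
23 | (1R,2S,4R,5R)-4-bromo-2-[(2S,3S,5S)-5-bromo-3-hydroxy-2,6,6-trimethyloxan-2-yl]-5-chloro-5-methylcyclohexyl acetate | CC(=O)O[C@@H]1C[C@@](C)(Cl)[C@H](Br)C[C@@H]1[C@]1(C)OC(C)(C)[C@@H](Br)C[C@@H]1O | target

## Step count and risk

Total steps: 16. Longest linear sequence: 15 (steps 1 and 3–16; step 2 is a one-step side branch).

**Most likely to fail, with one fallback each**

- **Step 12 (one-flask bromide opening and chloride relay).** The chlorination is untested: chloride may open the bromonium at C2, the cation may eliminate or be captured by the axial C5 acetate, and the acetate may suffer in concentrated acid. Fallback, setting out from 16 and coming back at 18: open the cyclic sulfate with LiBr and hydrolyse the sulfate monoester under the standard mild conditions (cat. H2SO4, one equivalent of water, THF) to isolate the tertiary bromohydrin acetal F1. Convert its tertiary hydroxyl into the chloride by deoxychlorination with SOCl2 in ether without base (chlorosulfite ion pair, retention, again guided by the neighbouring bromine) to give the bromochloride acetal F2. Hydrolyse the acetal with aqueous trifluoroacetic acid to reach 18.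

- **Step 16 (bromoetherification).** The 5-exo mode (oxolane with a bromoisopropyl group) and the C10 epimer can compete with the desired 6-endo chair. Fallback, setting out from 21 and coming back at 22: epoxidise the prenyl olefin with the D-fructose-derived Shi ketone and Oxone to the (10R)-epoxide F3. Open it at the secondary C10 with Li2NiBr4 (SN2, inversion) to give the (10S)-bromo tertiary alcohol F4. Treat F4 with catalytic camphorsulfonic acid in MeNO2, so that the tertiary C11 hydroxyl ionises with bromine participation and the C7 hydroxyl closes the oxane at C11 to give 22, which is desilylated as in step 16; here C10 is fixed by the reagent and not by the chair preference.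

- **Step 7 (dithiane addition to the β-hydroxy methyl ketone).** Enolisation, retro-aldol cleavage or weak lithium chelation could erode yield and selectivity. Fallback, setting out from 9 and coming back at 11: silylate the C5 hydroxyl (TBSOTf, 2,6-lutidine) to the silyl Weinreb amide F5. Add 2-lithio-1,3-dithiane to obtain the acyl dithiane F6. Add methyl as the non-basic organocerium reagent (MeLi, CeCl3, −78 °C) under Felkin–Anh control of the non-chelating α-stereocenter C4, which gives the same C7 (S) configuration, to form the silyl-protected tertiary alcohol F7. Remove the silyl group with Bu4NF to reach 11.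

## Further compounds

F1 | step 12 | (1R,2S,4R,5R)-4-bromo-5-hydroxy-2-[(2S)-2-hydroxy-1,1-dimethoxypropan-2-yl]-5-methylcyclohexyl acetate | C[C@]1(O)[C@H](Br)C[C@@H]([C@H](OC(C)=O)C1)[C@](C)(O)C(OC)OC
F2 | step 12 | (1R,2S,4R,5R)-4-bromo-5-chloro-2-[(2S)-2-hydroxy-1,1-dimethoxypropan-2-yl]-5-methylcyclohexyl acetate | C[C@]1(Cl)[C@H](Br)C[C@@H]([C@H](OC(C)=O)C1)[C@](C)(O)C(OC)OC
F3 | step 16 | (1R,2S,4R,5R)-4-bromo-5-chloro-2-[(2S,3S)-4-[(2R)-3,3-dimethyloxiran-2-yl]-2-hydroxy-3-(triethylsilyloxy)butan-2-yl]-5-methylcyclohexyl acetate | C[C@]1(Cl)[C@H](Br)C[C@@H]([C@H](OC(C)=O)C1)[C@](C)(O)[C@@H](O[Si](CC)(CC)CC)C[C@H]1OC1(C)C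
F4 | step 16 | (1R,2S,4R,5R)-4-bromo-2-[(2S,3S,5S)-5-bromo-2,6-dihydroxy-6-methyl-3-(triethylsilyloxy)heptan-2-yl]-5-chloro-5-methylcyclohexyl acetate | C[C@]1(Cl)[C@H](Br)C[C@@H]([C@H](OC(C)=O)C1)[C@](C)(O)[C@@H](O[Si](CC)(CC)CC)C[C@H](Br)C(C)(C)O
F5 | step 7 | (1S,6R)-6-(tert-butyldimethylsilyloxy)-N-methoxy-N,4-dimethylcyclohex-3-ene-1-carboxamide | CC1=CC[C@@H]([C@H](O[Si](C)(C)C(C)(C)C)C1)C(=O)N(C)OC
F6 | step 7 | [(1S,6R)-6-(tert-butyldimethylsilyloxy)-4-methylcyclohex-3-en-1-yl](1,3-dithian-2-yl)methanone | CC1=CC[C@@H]([C@H](O[Si](C)(C)C(C)(C)C)C1)C(=O)C1SCCCS1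
F7 | step 7 | (1S)-1-[(1S,6R)-6-(tert-butyldimethylsilyloxy)-4-methylcyclohex-3-en-1-yl]-1-(1,3-dithian-2-yl)ethan-1-ol | CC1=CC[C@@H]([C@H](O[Si](C)(C)C(C)(C)C)C1)[C@](C)(O)C1SCCCS1
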